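**Plan**

- Numbering: ring A carries OMe at C1, OH at C3, ring B (2,5-dihydroxyphenyl) at C4 and the CH2CH2 bridge to ring C (3-hydroxyphenyl) at C5.
- Retrosynthesis: the four phenols are masked as benzyl ethers, then the two neighbouring bonds C5–CH2 and C4–C1' are cut together. This leaves ring A as the C4 iodide 2, ring C as the 2-bromoethyl compound 5 and ring B as the boronic acid 10.
- Enabling feature: the C3 oxygen, the C4 aryl group and the C5 alkyl group sit on three adjacent carbons of ring A. An iodide on the middle carbon C4, flanked by the C3 ether and a free C5–H, is the pattern that palladium/norbornene relay catalysis needs to alkylate C5 and arylate C4 in one pot.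
- Forward: each fragment is made in one or two steps; one palladium/norbornene operation attaches the chain and then ring B; hydrogenolysis of the four benzyl ethers ends the route. No ring is formed.
- Stereochemistry: the target has no stereocentre, so none has to be set.

Key step: step 6

Remark: the tri-ortho-substituted biaryl axis between rings A and B is assumed to be configurationally labile, as the descriptor-free target structure implies, so no axial chirality is controlled.

**Route**

Step 1
Reactants: 1 2-iodo-5-methoxyphenol
Product: 2 2-(benzyloxy)-1-iodo-4-methoxybenzene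
Conditions: BnBr (1.1 equiv), K2CO3 (2 equiv), DMF, rt
Reagents that add atoms: benzyl bromide, BrCc1ccccc1
Why: Williamson ether synthesis; the phenoxide is the only nucleophile present and the aryl iodide is inert to carbonate at room temperature.

Step 2
Reactants: 3 3-(2-hydroxyethyl)phenol
Product: 4 2-[3-(benzyloxy)phenyl]ethanol
Conditions: BnBr (1.05 equiv), K2CO3 (1.5 equiv), acetone, reflux
Reagents that add atoms: benzyl bromide, BrCc1ccccc1
Why: Williamson ether synthesis, chemoselective because K2CO3 ionises only the phenol and leaves the much less acidic primary alcohol unalkylated.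

Step 3
Reactants: 4 2-[3-(benzyloxy)phenyl]ethanol
Product: 5 1-(benzyloxy)-3-(2-bromoethyl)benzene
Conditions: CBr4 (1.2 equiv), PPh3 (1.25 equiv), CH2Cl2, 0 °C to rt
Reagents that add atoms: carbon tetrabromide, BrC(Br)(Br)Br
Why: Appel reaction; bromide displaces the alkoxyphosphonium group at the primary carbon by SN2 under neutral conditions, which spare the benzyl ether and should not cause elimination to the styrene.

Step 4
Reactants: 6 2-bromobenzene-1,4-diol
Product: 7 1,4-bis(benzyloxy)-2-bromobenzene
Conditions: BnBr (2.4 equiv), K2CO3 (3 equiv), degassed DMF, N2, rt to 50 °C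
Reagents that add atoms: benzyl bromide, BrCc1ccccc1
Why: Double Williamson ether synthesis; exclusion of air keeps the hydroquinone from being oxidised while both phenoxides are alkylated.

Step 5
Reactants: 7 1,4-bis(benzyloxy)-2-bromobenzene
Product: 10 [2,5-bis(benzyloxy)phenyl]boronic acid, via aryllithium 8 (not isolated), via lithium aryltriisopropoxyborate 9 (not isolated)
Conditions: n-BuLi (1.05 equiv), THF, −78 °C; B(OiPr)3 (1.5 equiv), −78 °C to rt; 1 M aq HCl, 0 °C
Reagents that add atoms: triisopropyl borate, CC(C)OB(OC(C)C)OC(C)C; water, O
Why: Bromine–lithium exchange at −78 °C is much faster than deprotonation of the benzylic ether positions; the aryllithium is trapped by the borate ester, and mild acidic hydrolysis of the ate complex should release the boronic acid.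

Step 6
Reactants: 2 2-(benzyloxy)-1-iodo-4-methoxybenzene; 5 1-(benzyloxy)-3-(2-bromoethyl)benzene; 10 [2,5-bis(benzyloxy)phenyl]boronic acid
Product: 11 2,2',5'-tris(benzyloxy)-6-{2-[3-(benzyloxy)phenyl]ethyl}-4-methoxy-1,1'-biphenyl
Conditions: Pd(OAc)2 (10 mol %), tri(2-furyl)phosphine (20 mol %), norbornene (2 equiv), K2CO3 (4 equiv), 5 (2.5 equiv), 10 (1.5 equiv), degassed DMF, rt to 60 °C
Reagents that add atoms: none
Why: Zerovalent palladium adds to the C4–I bond of 2, norbornene inserts, and the norbornylpalladium metalates the only free ortho position, C5–H, to a five-membered aryl–norbornyl palladacycle; bromide 5 adds oxidatively to this divalent palladacycle to give tetravalent palladium, and reductive elimination forms the C5–CH2 bond. With C3 (benzyloxy) and C5 (alkyl) both substituted, steric strain drives β-carbon elimination of norbornene, and the divalent arylpalladium at C4 transmetalates with boronic acid 10 and reductively eliminates to form the C4–C1' bond and return zerovalent palladium. The closest known reaction type is the three-component Catellani reaction of ortho-substituted aryl iodides with primary alkyl bromides and arylboronic acids, that is ortho-alkylation with ipso Suzuki–Miyaura termination. No ring is closed and no stereocentre is formed. The step needs a single alkylation at C5 and arylation only at C4: the C3 benzyloxy group blocks the second ortho position so that over-alkylation cannot occur, the ortho substituent and the excess of norbornene make insertion into the first arylpalladium faster than its direct coupling with the hindered boronic acid, and norbornene leaves only after C5 has been alkylated. The excess of 5 and the mild K2CO3/DMF system at moderate temperature are chosen to keep E2 loss of HBr from the phenethyl bromide slow, and the excess of 10 to let transmetalation outrun C–H arylation of the nearby benzyl and phenethyl arenes.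

Step 7
Reactants: 11 2,2',5'-tris(benzyloxy)-6-{2-[3-(benzyloxy)phenyl]ethyl}-4-methoxy-1,1'-biphenyl
Product: 12 6-[2-(3-hydroxyphenyl)ethyl]-4-methoxy-[1,1'-biphenyl]-2,2',5'-triol
Conditions: H2 (1 atm), 10% Pd/C, EtOAc/MeOH, rt; filtration and concentration under argon
Reagents that add atoms: none
Why: Catalytic hydrogenolysis of the four aryl benzyl ethers; the aryl methyl ether, the saturated CH2CH2 bridge and the arene rings are inert under these conditions, and air is excluded in the work-up because the product contains a hydroquinone.

**Compound list**

1 | 2-iodo-5-methoxyphenol | COc1ccc(I)c(O)c1 | starting material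
2 | 2-(benzyloxy)-1-iodo-4-methoxybenzene | COc1ccc(I)c(OCc2ccccc2)c1 | intermediate
3 | 3-(2-hydroxyethyl)phenol | OCCc1cccc(O)c1 | starting material
4 | 2-[3-(benzyloxy)phenyl]ethanol | OCCc1cccc(OCc2ccccc2)c1 | intermediate
5 | 1-(benzyloxy)-3-(2-bromoethyl)benzene | BrCCc1cccc(OCc2ccccc2)c1 | intermediate
6 | 2-bromobenzene-1,4-diol | Oc1ccc(O)c(Br)c1 | starting material
7 | 1,4-bis(benzyloxy)-2-bromobenzene | Brc1cc(OCc2ccccc2)ccc1OCc1ccccc1 | intermediate
8 | [2,5-bis(benzyloxy)phenyl]lithium | [Li]c1cc(OCc2ccccc2)ccc1OCc1ccccc1 | intermediate (not isolated)
9 | lithium [2,5-bis(benzyloxy)phenyl]tri(propan-2-yloxy)borate | [Li+].CC(C)O[B-](OC(C)C)(OC(C)C)c1cc(OCc2ccccc2)ccc1OCc1ccccc1 | intermediate (not isolated)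
10 | [2,5-bis(benzyloxy)phenyl]boronic acid | OB(O)c1cc(OCc2ccccc2)ccc1OCc1ccccc1 | intermediate
11 | 2,2',5'-tris(benzyloxy)-6-{2-[3-(benzyloxy)phenyl]ethyl}-4-methoxy-1,1'-biphenyl | COc1cc(OCc2ccccc2)c(-c2cc(OCc3ccccc3)ccc2OCc2ccccc2)c(CCc2cccc(OCc3ccccc3)c2)c1 | intermediate
12 | 6-[2-(3-hydroxyphenyl)ethyl]-4-methoxy-[1,1'-biphenyl]-2,2',5'-triol | COc1cc(O)c(-c2cc(O)ccc2O)c(CCc2cccc(O)c2)c1 | target

**Step count**

Total: 7 steps. Longest linear sequence: 4 steps (3 → 4 → 5 → 11 → 12, or 6 → 7 → 10 → 11 → 12).

**Steps most likely to fail**

Step 6. The ipso termination may fail to keep pace with the relay. The di-ortho-substituted arylpalladium at C4 could be lost to reduction, to Heck coupling with styrene formed by E2 elimination of the bromide, or to intramolecular C–H arylation before it transmetalates with the hindered ortho-alkoxy boronic acid. The fallback divides the two bond formations and reverses the polarity of the biaryl coupling. It sets out from 2 and 5: a Catellani ortho-alkylation with ipso borylation (Pd(OAc)2, PPh3, norbornene, K2CO3, bis(pinacolato)diboron, DMF) should give 2-{2-(benzyloxy)-6-{2-[3-(benzyloxy)phenyl]ethyl}-4-methoxyphenyl}-4,4,5,5-tetramethyl-1,3,2-dioxaborolane F1. Here the small diboron reagent terminates the hindered arylpalladium quickly. A Suzuki–Miyaura coupling of F1 with bromide 7 (Pd(OAc)2, SPhos, K3PO4, toluene/water, 90 °C) should then form the C4–C1' bond and return to the route at 11.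

Step 5. The organolithium stage may go astray through incomplete bromine–lithium exchange, butylation of the aryllithium by the 1-bromobutane formed, or benzylic metalation followed by Wittig rearrangement. The fallback avoids organolithium chemistry. It sets out from 7: a Miyaura borylation (bis(pinacolato)diboron, Pd(dppf)Cl2, KOAc, dioxane, 85 °C) should give 2-[2,5-bis(benzyloxy)phenyl]-4,4,5,5-tetramethyl-1,3,2-dioxaborolane F2. Oxidative cleavage of the pinacol ester (NaIO4, NH4OAc, acetone/water, rt) should then return to the route at 10.

Step 4. The hydroquinone may be oxidised by air under the basic alkylation conditions, and the hydroxyl next to bromine may be benzylated only in part. The fallback forms the C–Br bond last instead of the C–O bonds. It does not start from a numbered compound but from commercial 1,4-bis(benzyloxy)benzene F3, which takes the place of 6. Electrophilic bromination with N-bromosuccinimide (1.0 equiv, MeCN/CH2Cl2, rt) can give only one monobromide, because the four ring positions of F3 are equivalent, and returns to the route at 7.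

**Further compounds**

F1 | step 6 | 2-{2-(benzyloxy)-6-{2-[3-(benzyloxy)phenyl]ethyl}-4-methoxyphenyl}-4,4,5,5-tetramethyl-1,3,2-dioxaborolane | COc1cc(OCc2ccccc2)c(B2OC(C)(C)C(C)(C)O2)c(CCc2cccc(OCc3ccccc3)c2)c1
F2 | step 5 | 2-[2,5-bis(benzyloxy)phenyl]-4,4,5,5-tetramethyl-1,3,2-dioxaborolane | CC1(C)OB(OC1(C)C)c1cc(OCc2ccccc2)ccc1OCc1ccccc1
F3 | step 4 | 1,4-bis(benzyloxy)benzene | c1ccc(COc2ccc(OCc3ccccc3)cc2)cc1
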